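**Plan**
- Retrosynthesis: both epoxides go back to the (E,E)-1(10),4-diene, and the two esters to an 8,13-diol held as a cyclic silylene. The C5–C6 bond and the lactone O–C12 bond are then cut together, giving an acyclic (E)-alkenyl iodide / (Z)-formyl acrylate silyl ester. That comes from a butenolide by γ-oxidation, the butenolide from a dihydroxy ketone by intramolecular Horner–Wadsworth–Emmons reaction, and the ketone by C8–C9 alkylation.
- Forward: the C1–C5/C9/C10 chain is built first and joined at C8–C9 to a dioxanone hydrazone. Then follow the butenolide (C7=C11), the temporary O8–Si–O13 ring, the silyloxyfuran, the C6 aldehyde, closure of the ten-membered ring together with the butenolide, the esters, and last the epoxides.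
- Enabling feature: C6 is both the carbinol carbon of the butenolide (ring O–C12–C11=C7–C6) and a member of the carbocycle, and C5 is the vinylic CH of C4=C5 before epoxidation. An alkenylchromium at C5 adding to a C6 aldehyde held cis to the C12 ester across C7=C11 therefore closes both rings at once.
- Stereochemistry: C8 comes from the SAMP auxiliary. C6 comes from C8, relayed by the seven-membered silylene ring (not in the target, removed in step 16). The four epoxide centres come from peripheral attack on the E,E-diene ring.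

Key step: step 15

Remark: germacrane numbering is used throughout (ring C1–C10, C11–C13 on C7, C14 on C10, C15 on C4). The descriptor at C6 is R in the triene intermediates and S in 30 for the same geometry, because C5 outranks C7 only once it carries oxygen.

**Step 1**
Reactants: 1 pent-4-yn-1-ol
Product: 3 (E)-5-iodo-4-methylpent-4-en-1-ol, via alkenylalane 2 (not isolated)
Conditions: Me3Al, Cp2ZrCl2 (cat.), CH2Cl2, 0 °C to rt; then I2, THF, −30 to 0 °C
Reagents that add atoms: trimethylaluminium, C[Al](C)C; iodine, II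
Why: Negishi carboalumination adds methyl and aluminium syn across the terminal alkyne (methyl to the internal carbon), and iodinolysis with retention should give the E-alkenyl iodide that carries C15 and the future C4=C5 geometry.

**Step 2**
Reactants: 3 (E)-5-iodo-4-methylpent-4-en-1-ol; 4 ethyl 2-(triphenylphosphoranylidene)propanoate
Product: 6 ethyl (2E,6E)-7-iodo-2,6-dimethylhepta-2,6-dienoate, via aldehyde 5 (not isolated)
Conditions: Dess–Martin periodinane, NaHCO3, CH2Cl2, 0 °C to rt; then 4, rt
Reagents that add atoms: none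
Why: Oxidation to the aldehyde and Wittig reaction with the stabilised ylide in the same flask should give the E-trisubstituted enoate, which fixes the C1=C10 geometry.

**Step 3**
Reactants: 6 ethyl (2E,6E)-7-iodo-2,6-dimethylhepta-2,6-dienoate
Product: 7 (2E,6E)-7-iodo-2,6-dimethylhepta-2,6-dien-1-ol
Conditions: iBu2AlH, CH2Cl2, −78 °C
Reagents that add atoms: none
Why: 1,2-Reduction of the enoate with diisobutylaluminium hydride gives the allylic alcohol and leaves the alkenyl iodide untouched.

**Step 4**
Reactants: 7 (2E,6E)-7-iodo-2,6-dimethylhepta-2,6-dien-1-ol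
Product: 8 (1E,5E)-7-bromo-1-iodo-2,6-dimethylhepta-1,5-diene
Conditions: CBr4, PPh3, CH2Cl2, −20 to 0 °C
Reagents that add atoms: carbon tetrabromide, BrC(Br)(Br)Br
Why: Appel bromination of the primary allylic alcohol proceeds by direct substitution, without allylic transposition or loss of olefin geometry.

**Step 5**
Reactants: 9 2,2-dimethyl-1,3-dioxan-5-one; 10 (S)-1-amino-2-(methoxymethyl)pyrrolidine (SAMP)
Product: 11 (S)-N-(2,2-dimethyl-1,3-dioxan-5-ylidene)-2-(methoxymethyl)pyrrolidin-1-amine
Conditions: cyclohexane, reflux, water separator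
Reagents that add atoms: none
Why: Condensation of the ketone with the hydrazine gives the chiral hydrazone of the dihydroxyacetone equivalent that will supply C6, C7 and C8.

**Step 6**
Reactants: 11 (S)-N-(2,2-dimethyl-1,3-dioxan-5-ylidene)-2-(methoxymethyl)pyrrolidin-1-amine; 8 (1E,5E)-7-bromo-1-iodo-2,6-dimethylhepta-1,5-diene
Product: 13 (S)-N-{(4S)-4-[(2E,6E)-7-iodo-2,6-dimethylhepta-2,6-dien-1-yl]-2,2-dimethyl-1,3-dioxan-5-ylidene}-2-(methoxymethyl)pyrrolidin-1-amine, via lithium azaenolate 12 (not isolated)
Conditions: tBuLi, THF, −78 °C; then 8, −100 to −78 °C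
Reagents that add atoms: none
Why: SAMP-hydrazone alkylation: the methoxy-chelated lithium azaenolate is alkylated by the allylic bromide on the face dictated by the auxiliary, forming C8–C9 and setting C8 as S; the base is consumed before the iodide-bearing electrophile is added.

**Step 7**
Reactants: 13 the alkylated SAMP hydrazone
Product: 15 (3S,5E,9E)-1,3-dihydroxy-10-iodo-5,9-dimethyldeca-5,9-dien-2-one, via dioxanone 14 (not isolated)
Conditions: sat. aq. oxalic acid, Et2O, rt; then 1 M HCl, THF, rt
Reagents that add atoms: water, O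
Why: Mild acidic hydrolysis cleaves the hydrazone without epimerising the α-centre, and stronger aqueous acid then removes the acetonide, exposing the C6 primary and C8 secondary hydroxyls beside the C7 ketone.

**Step 8**
Reactants: 16 diethyl (2-hydroxyethyl)phosphonate
Product: 17 diethyl {2-[(tert-butyldimethylsilyl)oxy]ethyl}phosphonate
Conditions: TBSCl, imidazole, CH2Cl2, rt
Reagents that add atoms: tert-butyldimethylsilyl chloride, CC(C)(C)[Si](C)(C)Cl
Why: Standard silylation protects the hydroxyl that will become O-13.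

**Step 9**
Reactants: 17 diethyl {2-[(tert-butyldimethylsilyl)oxy]ethyl}phosphonate
Product: 18 3-[(tert-butyldimethylsilyl)oxy]-2-(diethoxyphosphoryl)propanoic acid
Conditions: LiN(iPr)2 (2.2 equiv), THF, −78 °C; CO2; cold 1 M HCl work-up
Reagents that add atoms: carbon dioxide, O=C=O
Why: α-Lithiation of the alkylphosphonate and carboxylation at −78 °C (cold enough to suppress β-elimination of the silyloxide) gives the phosphonoacetic acid that carries C11, C12 and C13.

**Step 10**
Reactants: 15 (3S,5E,9E)-1,3-dihydroxy-10-iodo-5,9-dimethyldeca-5,9-dien-2-one; 18 3-[(tert-butyldimethylsilyl)oxy]-2-(diethoxyphosphoryl)propanoic acid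
Product: 19 (3S,5E,9E)-3-hydroxy-10-iodo-5,9-dimethyl-2-oxodeca-5,9-dien-1-yl 3-[(tert-butyldimethylsilyl)oxy]-2-(diethoxyphosphoryl)propanoate
Conditions: dicyclohexylcarbodiimide, DMAP (cat.), CH2Cl2, −20 to 0 °C
Reagents that add atoms: none
Why: Carbodiimide esterification with one equivalent of acid at low temperature should acylate the primary C6 hydroxyl in preference to the hindered secondary C8 hydroxyl.

**Step 11**
Reactants: 19 the phosphonoacetate ester
Product: 21 4-[(1S,3E,7E)-1-hydroxy-8-iodo-3,7-dimethylocta-3,7-dien-1-yl]-3-(hydroxymethyl)furan-2(5H)-one, via silyl ether 20 (not isolated)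
Conditions: LiCl, iPr2NEt, MeCN, 0 °C to rt; then HCl in MeOH, 0 °C to rt
Reagents that add atoms: none
Why: Intramolecular Horner–Wadsworth–Emmons reaction (Masamune–Roush conditions) onto the C7 ketone closes the butenolide, so the tetrasubstituted C7=C11 bond is formed with C6 and C12 necessarily cis; acidic methanolysis then frees O-13.

**Step 12**
Reactants: 21 the diol butenolide
Product: 22 silylene acetal: butenolide 21 with O-8 and O-13 bridged by Si(tBu)2 (seven-membered 1,3,2-dioxasilepine fused at C7=C11)
Conditions: tBu2Si(OTf)2, 2,6-lutidine, CH2Cl2, 0 °C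
Reagents that add atoms: di-tert-butylsilyl bis(trifluoromethanesulfonate), CC(C)(C)[Si](OS(=O)(=O)C(F)(F)F)(OS(=O)(=O)C(F)(F)F)C(C)(C)C
Why: Silylene formation across the cis-disposed 1,4-diol protects both hydroxyls as poor leaving groups and builds a ring absent from the target, whose purpose is to fix the rotamer about C7–C8 for step 15.

**Step 13**
Reactants: 22 the silylene acetal
Product: 23 2-(triisopropylsilyloxy)furan derived from 22 (silyl enol ether at C12, free furan CH at C6)
Conditions: iPr3SiOTf, Et3N, CH2Cl2, 0 °C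
Reagents that add atoms: triisopropylsilyl trifluoromethanesulfonate, CC(C)[Si](OS(=O)(=O)C(F)(F)F)(C(C)C)C(C)C
Why: Soft enolisation of the butenolide at its γ-CH2 gives the aromatic silyloxyfuran; both oxygens on the side arms are silyl ethers, so vinylogous β-elimination is not expected.

**Step 14**
Reactants: 23 the 2-silyloxyfuran
Product: 24 triisopropylsilyl (7S)-2,2-di-tert-butyl-6-formyl-7-[(2E,6E)-7-iodo-2,6-dimethylhepta-2,6-dien-1-yl]-4,7-dihydro-1,3,2-dioxasilepine-5-carboxylate
Conditions: dimethyldioxirane (1 equiv, acetone), CH2Cl2, −78 °C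
Reagents that add atoms: dimethyldioxirane, CC1(C)OO1
Why: Oxygen transfer to the very electron-rich silyloxyfuran, followed by ring opening with silyl migration, is a known route to silyl (Z)-4-oxo-2-enoates; it raises C6 to the aldehyde level with the Z geometry fixed, and at −78 °C with one equivalent the isolated olefin and the iodide should not compete.

**Step 15**
Reactants: 24 the (Z)-formyl silyl ester
Product: 26 (6R,8S)-8,13-(di-tert-butylsilylenedioxy)germacra-1(10)E,4E,7(11)-trien-12,6-olide, via hydroxy silyl ester 25 (not isolated)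
Conditions: CrCl2 (excess), NiCl2 (cat.), DMSO/THF, rt, high dilution, slow addition of 24
Reagents that add atoms: none
Why: Zerovalent nickel inserts into the C5–I bond, transmetalation gives an alkenyl species of trivalent chromium, and this adds 1,2 to the C6 aldehyde (Nozaki–Hiyama–Kishi reaction; closest precedent is the closure of alkenyl iodide–aldehydes to nine- and ten-membered carbocycles), after which the chromium alkoxide 25 attacks the cis-disposed C12 silyl ester and expels the silanolate. The carbocycle closes by 10-exo-trig addition and the butenolide by 5-exo-trig acyl substitution, so one operation forms C5–C6 and O–C12 and both rings. The new C6 centre is controlled by C8 through the silylene ring: the ring holds O-8 on the C13 side and below the C7=C11 plane, which for the 8S centre places C9 above that plane, and the short C9–C5 chain should then deliver C5 to the upper face of the planar formyl group, giving the 6,8 relationship of the target. Without the ring, allylic 1,3-strain with C13 would turn H-8 into the plane and put C9 on the other face. The step also needs 1,2- rather than 1,4-addition (inherent to organochromium reagents), cyclisation rather than oligomerisation (high dilution, slow addition) and retention of the E geometry at C4=C5 (alkenylchromium species keep their configuration).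

**Step 16**
Reactants: 26 the silylene-protected macrolactone
Product: 27 (6R,8S)-8,13-dihydroxygermacra-1(10)E,4E,7(11)-trien-12,6-olide
Conditions: HF·pyridine, pyridine, THF, 0 °C
Reagents that add atoms: none
Why: Buffered fluoride removes the silylene without exposing the acid-sensitive 1,5-diene or the base-sensitive γ-position of the butenolide to harsh conditions.

**Step 17**
Reactants: 27 the 8,13-diol
Product: 28 (6R,8S)-13-acetoxy-8-hydroxygermacra-1(10)E,4E,7(11)-trien-12,6-olide
Conditions: AcCl, 2,4,6-collidine, CH2Cl2, −78 °C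
Reagents that add atoms: acetyl chloride, CC(Cl)=O
Why: At low temperature with a hindered pyridine base, the primary allylic C13 hydroxyl should be acetylated selectively over the hindered secondary C8 hydroxyl.

**Step 18**
Reactants: 28 the 13-acetate
Product: 29 (6R,8S)-13-acetoxy-8-(2-methylpropanoyloxy)germacra-1(10)E,4E,7(11)-trien-12,6-olide
Conditions: iPrCOCl, pyridine, DMAP (cat.), CH2Cl2, 0 °C
Reagents that add atoms: 2-methylpropanoyl chloride, CC(C)C(Cl)=O
Why: Acylation at oxygen installs the isobutyrate with retention at C8; pyridine is too weak a base to deprotonate C6 or to trigger loss of the 13-acetate.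

**Step 19**
Reactants: 29 the triene diester
Product: 30 (1R,4R,5R,6S,8S,10R)-13-acetoxy-1,10:4,5-diepoxy-8-(2-methylpropanoyloxy)germacr-7(11)-en-12,6-olide
Conditions: dimethyldioxirane (excess, acetone), CH2Cl2, −20 to 0 °C
Reagents that add atoms: dimethyldioxirane, CC1(C)OO1
Why: The neutral dioxirane epoxidises the two electron-rich trisubstituted E-olefins from the outer face of the ten-membered ring and leaves the electron-poor butenolide; at C4=C5, allylic 1,3-strain with C15 keeps H-6 in the olefin plane, so the outer face is syn to the lactone oxygen (threo, 4R,5R), and in the crossed conformer with C14 and C15 on the same side the outer face of C1=C10 gives 1R,10R, both epoxides being trans from the E geometry.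

**Compound list**
1 | pent-4-yn-1-ol | C#CCCCO | starting material
2 | [(E)-5-(dimethylalumanyloxy)-2-methylpent-1-en-1-yl]dimethylalane | C[Al](C)OCCC/C(C)=C/[Al](C)C | intermediate
3 | (E)-5-iodo-4-methylpent-4-en-1-ol | OCCC/C(C)=C/I | intermediate
4 | ethyl 2-(triphenylphosphoranylidene)propanoate | CCOC(=O)C(C)=P(c1ccccc1)(c1ccccc1)c1ccccc1 | starting material
5 | (E)-5-iodo-4-methylpent-4-enal | O=CCC/C(C)=C/I | intermediate
6 | ethyl (2E,6E)-7-iodo-2,6-dimethylhepta-2,6-dienoate | CCOC(=O)/C(C)=C/CC/C(C)=C/I | intermediate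
7 | (2E,6E)-7-iodo-2,6-dimethylhepta-2,6-dien-1-ol | OC/C(C)=C/CC/C(C)=C/I | intermediate
8 | (1E,5E)-7-bromo-1-iodo-2,6-dimethylhepta-1,5-diene | BrC/C(C)=C/CC/C(C)=C/I | intermediate
9 | 2,2-dimethyl-1,3-dioxan-5-one | CC1(C)OCC(=O)CO1 | starting material
10 | (S)-1-amino-2-(methoxymethyl)pyrrolidine (SAMP) | COC[C@@H]1CCCN1N | starting material
11 | (S)-N-(2,2-dimethyl-1,3-dioxan-5-ylidene)-2-(methoxymethyl)pyrrolidin-1-amine | COC[C@@H]1CCCN1N=C1COC(C)(C)OC1 | intermediate
12 | lithium azaenolate of 11 | COC[C@@H]1CCCN1N([Li])C1=COC(C)(C)OC1 | intermediate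
13 | (S)-N-{(4S)-4-[(2E,6E)-7-iodo-2,6-dimethylhepta-2,6-dien-1-yl]-2,2-dimethyl-1,3-dioxan-5-ylidene}-2-(methoxymethyl)pyrrolidin-1-amine | COC[C@@H]1CCCN1N=C1COC(C)(C)O[C@H]1C/C(C)=C/CC/C(C)=C/I | intermediate
14 | (S)-4-[(2E,6E)-7-iodo-2,6-dimethylhepta-2,6-dien-1-yl]-2,2-dimethyl-1,3-dioxan-5-one | CC1(C)OCC(=O)[C@H](C/C(C)=C/CC/C(C)=C/I)O1 | intermediate
15 | (3S,5E,9E)-1,3-dihydroxy-10-iodo-5,9-dimethyldeca-5,9-dien-2-one | OCC(=O)[C@@H](O)C/C(C)=C/CC/C(C)=C/I | intermediate
16 | diethyl (2-hydroxyethyl)phosphonate | CCOP(=O)(CCO)OCC | starting material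
17 | diethyl {2-[(tert-butyldimethylsilyl)oxy]ethyl}phosphonate | CCOP(=O)(CCO[Si](C)(C)C(C)(C)C)OCC | intermediate
18 | 3-[(tert-butyldimethylsilyl)oxy]-2-(diethoxyphosphoryl)propanoic acid | CCOP(=O)(OCC)C(CO[Si](C)(C)C(C)(C)C)C(=O)O | intermediate
19 | (3S,5E,9E)-3-hydroxy-10-iodo-5,9-dimethyl-2-oxodeca-5,9-dien-1-yl 3-[(tert-butyldimethylsilyl)oxy]-2-(diethoxyphosphoryl)propanoate | CCOP(=O)(OCC)C(CO[Si](C)(C)C(C)(C)C)C(=O)OCC(=O)[C@@H](O)C/C(C)=C/CC/C(C)=C/I | intermediate
20 | 3-{[(tert-butyldimethylsilyl)oxy]methyl}-4-[(1S,3E,7E)-1-hydroxy-8-iodo-3,7-dimethylocta-3,7-dien-1-yl]furan-2(5H)-one | O=C1OCC([C@@H](O)C/C(C)=C/CC/C(C)=C/I)=C1CO[Si](C)(C)C(C)(C)C | intermediate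
21 | 4-[(1S,3E,7E)-1-hydroxy-8-iodo-3,7-dimethylocta-3,7-dien-1-yl]-3-(hydroxymethyl)furan-2(5H)-one | O=C1OCC([C@@H](O)C/C(C)=C/CC/C(C)=C/I)=C1CO | intermediate
22 | butenolide 21 with O-8 and O-13 bridged by Si(tBu)2 (8S; seven-membered 1,3,2-dioxasilepine fused at C7=C11) | O=C1OCC2=C1CO[Si](C(C)(C)C)(C(C)(C)C)O[C@H]2C/C(C)=C/CC/C(C)=C/I | intermediate
23 | 2-(triisopropylsilyloxy)furan derived from 22 | CC(C)[Si](Oc1occ2c1CO[Si](C(C)(C)C)(C(C)(C)C)O[C@H]2C/C(C)=C/CC/C(C)=C/I)(C(C)C)C(C)C | intermediate
24 | triisopropylsilyl (7S)-2,2-di-tert-butyl-6-formyl-7-[(2E,6E)-7-iodo-2,6-dimethylhepta-2,6-dien-1-yl]-4,7-dihydro-1,3,2-dioxasilepine-5-carboxylate | O=CC1=C(C(=O)O[Si](C(C)C)(C(C)C)C(C)C)CO[Si](C(C)(C)C)(C(C)(C)C)O[C@H]1C/C(C)=C/CC/C(C)=C/I | intermediate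
25 | triisopropylsilyl ester of (6R,8S)-8,13-(di-tert-butylsilylenedioxy)-6-hydroxygermacra-1(10)E,4E,7(11)-trien-12-oic acid | CC(C)(C)[Si]1(C(C)(C)C)OCC(C(=O)O[Si](C(C)C)(C(C)C)C(C)C)=C2[C@@H](O1)C/C(C)=C/CC/C(C)=C/[C@H]2O | intermediate
26 | (6R,8S)-8,13-(di-tert-butylsilylenedioxy)germacra-1(10)E,4E,7(11)-trien-12,6-olide | CC(C)(C)[Si]1(C(C)(C)C)OCC2=C3[C@@H](O1)C/C(C)=C/CC/C(C)=C/[C@H]3OC2=O | intermediate
27 | (6R,8S)-8,13-dihydroxygermacra-1(10)E,4E,7(11)-trien-12,6-olide | OCC1=C2[C@@H](O)C/C(C)=C/CC/C(C)=C/[C@H]2OC1=O | intermediate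
28 | (6R,8S)-13-acetoxy-8-hydroxygermacra-1(10)E,4E,7(11)-trien-12,6-olide | CC(=O)OCC1=C2[C@@H](O)C/C(C)=C/CC/C(C)=C/[C@H]2OC1=O | intermediate
29 | (6R,8S)-13-acetoxy-8-(2-methylpropanoyloxy)germacra-1(10)E,4E,7(11)-trien-12,6-olide | CC(=O)OCC1=C2[C@@H](OC(=O)C(C)C)C/C(C)=C/CC/C(C)=C/[C@H]2OC1=O | intermediate
30 | (1R,4R,5R,6S,8S,10R)-13-acetoxy-1,10:4,5-diepoxy-8-(2-methylpropanoyloxy)germacr-7(11)-en-12,6-olide | CC(=O)OCC1=C2[C@@H](OC(=O)C(C)C)C[C@@]3(C)O[C@@H]3CC[C@@]3(C)O[C@@H]3[C@H]2OC1=O | target

**Totals**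
Total step count: 19. Longest linear sequence: 16 steps (steps 1–4, 6, 7, 10–19).

**Steps most likely to fail**

Step 15. The alkenylchromium may attack the other face of the C6 aldehyde, because the conformational argument for the tethered substrate is qualitative, or divalent chromium may reduce the electron-poor formyl acrylate before the C–C bond forms. The fallback sets out from 20 (isolated by leaving out the acid stage of step 11) and returns at 29. It runs the same closure without the silylene ring, so that allylic 1,3-strain with C13, not the tether, fixes the C8 rotamer (H-8 in the C7=C11 plane, C9 on the opposite face), which should reverse the face of attack at C6. Compound 20 is acylated (iPrCOCl, pyridine, DMAP) to the 8-O-isobutyrate butenolide F1, converted with iPr3SiOTf/Et3N into the silyloxyfuran F2, and oxidised with dimethyldioxirane to the acyclic (Z)-formyl silyl ester F3. Closure with CrCl2/NiCl2 gives the macrolactone F4, HF·pyridine frees the 13-alcohol F5, and acetylation (AcCl, pyridine) gives 29.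

Step 19. A second ring conformer may be populated, so that the oxidant reaches the other face of C1=C10, or a mono-epoxide may undergo transannular cyclisation. The fallback sets out from 29 and returns at 30. It replaces conformational control by reagent control in two stages: Shi epoxidation with the D-fructose-derived ketone (Oxone, buffer at pH 8, MeCN/dimethoxymethane/water, 0 °C) should oxidise the more electron-rich C1=C10 bond first and, by the spiro transition-state model, give the 1R,10R mono-epoxide F6. Dimethyldioxirane then epoxidises C4=C5 of F6 under the local control of C6 and gives 30.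

Step 14. Oxygen transfer may also reach the C1=C10 olefin or the iodine, and the silyl ester may hydrolyse to the unreactive lactol. The fallback sets out from 23 and returns at 26. Singlet oxygen (O2, tetraphenylporphyrin, light, CH2Cl2, −78 °C; then PPh3) adds to the silyloxyfuran in a [4+2] sense and should leave the isolated olefin and the iodide alone; reduction gives the γ-hydroxybutenolide F7. Alkylation of its ring-opened carboxylate (MeI, K2CO3, DMF, 0 °C) gives the methyl (Z)-formyl ester F8, which under the conditions of step 15 closes to 26 with loss of methanol.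

**Further compounds**
F1 | step 15 | 3-{[(tert-butyldimethylsilyl)oxy]methyl}-4-[(1S,3E,7E)-8-iodo-3,7-dimethyl-1-(2-methylpropanoyloxy)octa-3,7-dien-1-yl]furan-2(5H)-one | O=C1OCC([C@@H](OC(=O)C(C)C)C/C(C)=C/CC/C(C)=C/I)=C1CO[Si](C)(C)C(C)(C)C
F2 | step 15 | 2-(triisopropylsilyloxy)furan derived from F1 | CC(C)[Si](Oc1occ([C@@H](OC(=O)C(C)C)C/C(C)=C/CC/C(C)=C/I)c1CO[Si](C)(C)C(C)(C)C)(C(C)C)C(C)C
F3 | step 15 | triisopropylsilyl (2Z,4S,6E,10E)-2-{[(tert-butyldimethylsilyl)oxy]methyl}-3-formyl-11-iodo-6,10-dimethyl-4-(2-methylpropanoyloxy)undeca-2,6,10-trienoate | O=C/C(=C(/CO[Si](C)(C)C(C)(C)C)C(=O)O[Si](C(C)C)(C(C)C)C(C)C)[C@@H](OC(=O)C(C)C)C/C(C)=C/CC/C(C)=C/I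
F4 | step 15 | (6R,8S)-13-[(tert-butyldimethylsilyl)oxy]-8-(2-methylpropanoyloxy)germacra-1(10)E,4E,7(11)-trien-12,6-olide | CC(C)(C)[Si](C)(C)OCC1=C2[C@@H](OC(=O)C(C)C)C/C(C)=C/CC/C(C)=C/[C@H]2OC1=O
F5 | step 15 | (6R,8S)-13-hydroxy-8-(2-methylpropanoyloxy)germacra-1(10)E,4E,7(11)-trien-12,6-olide | OCC1=C2[C@@H](OC(=O)C(C)C)C/C(C)=C/CC/C(C)=C/[C@H]2OC1=O
F6 | step 19 | (1R,6R,8S,10R)-13-acetoxy-1,10-epoxy-8-(2-methylpropanoyloxy)germacra-4E,7(11)-dien-12,6-olide | CC(=O)OCC1=C2[C@@H](OC(=O)C(C)C)C[C@@]3(C)O[C@@H]3CC/C(C)=C/[C@H]2OC1=O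
F7 | step 14 | γ-hydroxybutenolide (C6 lactol, both epimers) of silylene acetal 22 | O=C1OC(O)C2=C1CO[Si](C(C)(C)C)(C(C)(C)C)O[C@H]2C/C(C)=C/CC/C(C)=C/I
F8 | step 14 | methyl (7S)-2,2-di-tert-butyl-6-formyl-7-[(2E,6E)-7-iodo-2,6-dimethylhepta-2,6-dien-1-yl]-4,7-dihydro-1,3,2-dioxasilepine-5-carboxylate | O=CC1=C(C(=O)OC)CO[Si](C(C)(C)C)(C(C)(C)C)O[C@H]1C/C(C)=C/CC/C(C)=C/I
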